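**Plan**
Tetralin numbering: C1 carries the aryl group, C2 the ester, C3 the CH2OH, C4 is CH2; ring A is the benzo ring (C4a to C8a), ring B the saturated ring.
Feature: the target is two guaiacyl C6–C3 units joined side chain to side chain (C2–C3) and side chain to ring A (C1–C8a), the skeleton of a cyclised 8–8 dehydrodimer of a ferulate ester.
Retrosynthesis: the C2 ester is traced to an acid, C3–CH2OH to an ester, C3–H/C4–H to a C3=C4 double bond, and the ring hydrogens ortho to the two phenols to bromine; the C1–C8a and C2–C3 bonds of ring B are then cut, leaving two molecules of methyl 5-bromoferulate.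
Forward: 5-bromovanillin gives the bromoferulate; one FeCl3 oxidation joins C2–C3 and closes ring B at C1–C8a; the C2 ester is saponified, the acid resolved, C3=C4 hydrogenated with loss of both bromines, the C3 ester reduced and the C2 acid re-esterified.
Stereochemistry: C1/C2 trans comes from the ring closure (racemic), the absolute configuration from crystallisation of the 1-phenylethylammonium salt of the half acid, and C3 from hydrogen addition anti to the C1 aryl group.
Key step: step 2

Assumption: the enantiomer of 1-phenylethylamine in step 4 is chosen so that the salt of the (1R,2S)-acid is the less soluble diastereomer.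

**Step 1**
Reactants: 1 5-bromovanillin; 2 monomethyl malonate
Product: 3 methyl (E)-5-bromoferulate [methyl (2E)-3-(3-bromo-4-hydroxy-5-methoxyphenyl)prop-2-enoate]
Conditions: pyridine, piperidine (cat.), 90 °C
Reagents that add atoms: none
Why: Knoevenagel–Doebner condensation of the aldehyde with the malonic half ester, followed by decarboxylative elimination, gives the cinnamate as the E isomer and tolerates the free phenol.

**Step 2**
Reactants: 3 methyl (E)-5-bromoferulate (two molecules)
Product: 6 racemic dimethyl trans-8-bromo-1-(3-bromo-4-hydroxy-5-methoxyphenyl)-7-hydroxy-6-methoxy-1,2-dihydronaphthalene-2,3-dicarboxylate (1R,2S enantiomer drawn), via bis-quinone methide 4 (not isolated), via arylidenesuccinate quinone methide 5 (not isolated)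
Conditions: FeCl3·6H2O, acetone/H2O, rt
Reagents that add atoms: none
Why: FeCl3 (trivalent iron) takes one electron from each of two phenols 3; the phenoxyl radicals, which carry spin at the carbon α to the ester, join there (C2–C3) to give bis-quinone methide 4, loss of the acidic C3 proton re-aromatises one half to the E-arylidene unit of 5, and its ring carbon para to the methoxy group then adds to the remaining methide carbon (C1–C8a) before proton loss restores the second arene. The closest known reaction type is the FeCl3 dimerisation of sinapate esters and other 3,5-disubstituted 4-hydroxycinnamates to 1-aryl-1,2-dihydronaphthalene-2,3-dicarboxylates. Ring B closes in a 6-exo-trig Friedel–Crafts-type 1,6-addition of the arene to the quinone methide. C2 arises in the radical coupling without facial bias, and C1 is set relative to it in the closure, the new bond forming on the face that leaves the aryl group anti to the C2 ester (trans, both pseudoaxial), so a racemic trans product should result. The step needs 8–8 rather than 8–5 or 8–O–4 coupling and closure para to the methoxy group: bromine occupies the ring position used in 8–5 coupling, the two ortho substituents screen the phenoxyl oxygen, and the methoxy group activates the ring carbon para to it.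

**Step 3**
Reactants: 6 racemic dihydronaphthalene diester
Product: 7 racemic trans-8-bromo-1-(3-bromo-4-hydroxy-5-methoxyphenyl)-7-hydroxy-6-methoxy-3-(methoxycarbonyl)-1,2-dihydronaphthalene-2-carboxylic acid (1R,2S enantiomer drawn)
Conditions: LiOH·H2O, THF/H2O (degassed), 0 °C to rt, Ar; then 1 M HCl
Reagents that add atoms: LiOH, [Li+].[OH-]
Why: Chemoselective saponification: with both phenols ionised, the C7 phenoxide donates through C4a and C4=C3 into the C3 ester (a 4-oxidocinnamate), so hydroxide should attack only the isolated C2 ester, and the 1,2-trans arrangement, being the more stable one, is kept.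

**Step 4**
Reactants: 7 racemic half acid
Product: 8 1-phenylethylammonium (1R,2S)-8-bromo-1-(3-bromo-4-hydroxy-5-methoxyphenyl)-7-hydroxy-6-methoxy-3-(methoxycarbonyl)-1,2-dihydronaphthalene-2-carboxylate
Conditions: 1-phenylethylamine (0.5 equiv, using the enantiomer that crystallises with the (1R,2S)-acid), EtOH/EtOAc, crystallise, recrystallise to constant rotation
Reagents that add atoms: 1-phenylethylamine, CC(N)c1ccccc1
Why: Classical resolution through diastereomeric salts: the carboxylic acid is the only group acidic enough to pair with half an equivalent of the amine, the salt of the (1R,2S)-acid should crystallise while the (1S,2R)-acid stays in solution, and the two bromine atoms allow the absolute configuration of the crystals to be confirmed by X-ray diffraction.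

**Step 5**
Reactants: 8 resolved ammonium salt
Product: 9 (1R,2S,3S)-7-hydroxy-1-(4-hydroxy-3-methoxyphenyl)-6-methoxy-3-(methoxycarbonyl)-1,2,3,4-tetrahydronaphthalene-2-carboxylic acid
Conditions: H2 (3 atm), 10% Pd/C, Et3N, MeOH, rt; then 1 M HCl
Reagents that add atoms: none
Why: Heterogeneous hydrogenation with hydrodebromination: H2 should add syn to C3=C4 from the face anti to the pseudoaxial C1 aryl group, as trans-1-aryl-1,2-dihydronaphthalenes generally do, which places the C3 ester trans to the C2 carboxyl group (3S), while Pd/C with Et3N cleaves both aryl–Br bonds and the acid wash removes the resolving amine.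

**Step 6**
Reactants: 9 tetralin half ester
Product: 10 (1R,2S,3S)-7-hydroxy-1-(4-hydroxy-3-methoxyphenyl)-3-(hydroxymethyl)-6-methoxy-1,2,3,4-tetrahydronaphthalene-2-carboxylic acid
Conditions: LiBH4, THF/MeOH, 0 °C to rt; then NH4Cl aq, 1 M HCl to pH 4, 0 °C
Reagents that add atoms: none
Why: Chemoselective ester reduction: LiBH4 first converts the acid and the phenols into lithium salts that resist borohydride and then reduces only the C3 methyl ester to the primary alcohol, leaving all three stereocentres untouched.

**Step 7**
Reactants: 10 hydroxy acid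
Product: 11 methyl (1R,2S,3S)-7-hydroxy-1-(4-hydroxy-3-methoxyphenyl)-3-(hydroxymethyl)-6-methoxy-1,2,3,4-tetrahydronaphthalene-2-carboxylate (target)
Conditions: Me3SiCHN2, MeOH/toluene, 0 °C
Reagents that add atoms: trimethylsilyldiazomethane, C[Si](C)(C)C=[N+]=[N-]
Why: Esterification with trimethylsilyldiazomethane: only the carboxylic acid is acidic enough to protonate the diazo compound at 0 °C, so the methyl ester should form without O-methylation of the phenols, and the neutral conditions avoid closure of the trans hydroxy ester to the lactone.

**Compound list**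
1 | 5-bromovanillin (3-bromo-4-hydroxy-5-methoxybenzaldehyde) | COc1cc(C=O)cc(Br)c1O | starting material
2 | monomethyl malonate (3-methoxy-3-oxopropanoic acid) | COC(=O)CC(=O)O | starting material
3 | methyl (E)-5-bromoferulate | COC(=O)/C=C/c1cc(OC)c(O)c(Br)c1 | intermediate
4 | bis-quinone methide: dimethyl 2,3-bis[(3-bromo-5-methoxy-4-oxocyclohexa-2,5-dien-1-ylidene)methyl]butanedioate (mixture of stereoisomers) | COC(=O)C(C=C1C=C(OC)C(=O)C(Br)=C1)C(C=C1C=C(OC)C(=O)C(Br)=C1)C(=O)OC | intermediate (not isolated)
5 | arylidenesuccinate quinone methide: dimethyl (2E)-2-[(3-bromo-4-hydroxy-5-methoxyphenyl)methylidene]-3-[(3-bromo-5-methoxy-4-oxocyclohexa-2,5-dien-1-ylidene)methyl]butanedioate (racemic) | COC(=O)/C(=C/c1cc(OC)c(O)c(Br)c1)C(C=C1C=C(OC)C(=O)C(Br)=C1)C(=O)OC | intermediate (not isolated)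
6 | racemic dimethyl trans-8-bromo-1-(3-bromo-4-hydroxy-5-methoxyphenyl)-7-hydroxy-6-methoxy-1,2-dihydronaphthalene-2,3-dicarboxylate (1R,2S enantiomer drawn) | COC(=O)[C@@H]1C(C(=O)OC)=Cc2cc(OC)c(O)c(Br)c2[C@H]1c1cc(Br)c(O)c(OC)c1 | intermediate
7 | racemic trans-8-bromo-1-(3-bromo-4-hydroxy-5-methoxyphenyl)-7-hydroxy-6-methoxy-3-(methoxycarbonyl)-1,2-dihydronaphthalene-2-carboxylic acid (1R,2S enantiomer drawn) | OC(=O)[C@@H]1C(C(=O)OC)=Cc2cc(OC)c(O)c(Br)c2[C@H]1c1cc(Br)c(O)c(OC)c1 | intermediate
8 | 1-phenylethylammonium salt of the (1R,2S)-acid (hand of the amine not drawn, here or in step 4) | [O-]C(=O)[C@@H]1C(C(=O)OC)=Cc2cc(OC)c(O)c(Br)c2[C@H]1c1cc(Br)c(O)c(OC)c1.CC([NH3+])c1ccccc1 | intermediate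
9 | (1R,2S,3S)-7-hydroxy-1-(4-hydroxy-3-methoxyphenyl)-6-methoxy-3-(methoxycarbonyl)-1,2,3,4-tetrahydronaphthalene-2-carboxylic acid | OC(=O)[C@@H]1[C@@H](C(=O)OC)Cc2cc(OC)c(O)cc2[C@H]1c1ccc(O)c(OC)c1 | intermediate
10 | (1R,2S,3S)-7-hydroxy-1-(4-hydroxy-3-methoxyphenyl)-3-(hydroxymethyl)-6-methoxy-1,2,3,4-tetrahydronaphthalene-2-carboxylic acid | OC(=O)[C@@H]1[C@@H](CO)Cc2cc(OC)c(O)cc2[C@H]1c1ccc(O)c(OC)c1 | intermediate
11 | methyl (1R,2S,3S)-7-hydroxy-1-(4-hydroxy-3-methoxyphenyl)-3-(hydroxymethyl)-6-methoxy-1,2,3,4-tetrahydronaphthalene-2-carboxylate | COC(=O)[C@@H]1[C@@H](CO)Cc2cc(OC)c(O)cc2[C@H]1c1ccc(O)c(OC)c1 | target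

**Count**
Total steps: 7. Longest linear sequence: 7 steps (1 to 11).

**Steps most likely to fail**

Step 2 (oxidative dimerisation). What may go wrong: coupling through the phenoxyl oxygen (8–O–4) or further oxidation of the product phenols competes, and the quinone methides may be captured by water before ring B closes, so the cyclised dimer forms in low amount. Fallback, setting out from 1 and returning at 6: 1 is condensed with malonic acid (pyridine, piperidine, 90 °C) to (E)-5-bromoferulic acid F1. Oxidation of F1 with FeCl3 in aqueous ethanol under O2 joins the two side chains as before, but each quinone methide is trapped at once by the carboxyl group of the other half, giving the racemic cis-fused 8–8 dilactone F2. Heating F2 in methanolic HCl then ionises the benzylic lactone C–O bonds, lets one half eliminate to the arylidene unit and the other alkylate ring A (the same C1–C8a closure), and esterifies both acids (Fischer esterification), which should deliver racemic 6.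

Step 4 (resolution). What may go wrong: the two diastereomeric salts co-crystallise or form a solid solution, so that enantiomeric enrichment stalls. Fallback, setting out from 6 and returning at 9: the enantiomers of diester 6 are separated by preparative supercritical-fluid chromatography on an amylose tris(3,5-dimethylphenylcarbamate) phase, and the dimethyl (1R,2S)-diester F3 is identified by X-ray diffraction (anomalous scattering of bromine). F3 is saponified under the conditions of step 3 to the free (1R,2S)-acid F4, and F4 is hydrogenated under the conditions of step 5 to reach 9.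

Step 5 (hydrogenation). What may go wrong: poor facial selectivity, hydrogen being delivered wholly or partly syn to the C1 aryl group so that the C3 ester ends up cis to the C2 carboxyl group. Fallback, setting out from 8 and returning at 9: the hydrogenation is run to full conversion whatever the face, giving the (1R,2S,3R)-epimer F5 alone or mixed with 9, and the crude acid is heated with NaOMe in MeOH. C3 is the only centre that can enolise (α to an ester; the neighbouring carboxylate is not deprotonated), so equilibration should drain F5 into the all-equatorial trans,trans acid 9 after acidification.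

**Further compounds**
F1 | step 2 | (E)-5-bromoferulic acid | OC(=O)/C=C/c1cc(OC)c(O)c(Br)c1
F2 | step 2 | racemic cis-fused 4,8-bis(3-bromo-4-hydroxy-5-methoxyphenyl)-3,7-dioxabicyclo[3.3.0]octane-2,6-dione, both aryl groups exo (one enantiomer drawn) | O=C1O[C@H](c3cc(OC)c(O)c(Br)c3)[C@@H]2[C@H]1[C@@H](c4cc(OC)c(O)c(Br)c4)OC2=O
F3 | step 4 | dimethyl (1R,2S)-8-bromo-1-(3-bromo-4-hydroxy-5-methoxyphenyl)-7-hydroxy-6-methoxy-1,2-dihydronaphthalene-2,3-dicarboxylate (single enantiomer) | COC(=O)[C@@H]1C(C(=O)OC)=Cc2cc(OC)c(O)c(Br)c2[C@H]1c1cc(Br)c(O)c(OC)c1
F4 | step 4 | (1R,2S)-8-bromo-1-(3-bromo-4-hydroxy-5-methoxyphenyl)-7-hydroxy-6-methoxy-3-(methoxycarbonyl)-1,2-dihydronaphthalene-2-carboxylic acid (single enantiomer, free acid) | OC(=O)[C@@H]1C(C(=O)OC)=Cc2cc(OC)c(O)c(Br)c2[C@H]1c1cc(Br)c(O)c(OC)c1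
F5 | step 5 | (1R,2S,3R)-7-hydroxy-1-(4-hydroxy-3-methoxyphenyl)-6-methoxy-3-(methoxycarbonyl)-1,2,3,4-tetrahydronaphthalene-2-carboxylic acid | OC(=O)[C@@H]1[C@H](C(=O)OC)Cc2cc(OC)c(O)cc2[C@H]1c1ccc(O)c(OC)c1
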